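## Structural features

The target is an elemane sesquiterpene lactone (elemane numbering throughout). It is a cyclohexane C5–C10 in which all six ring carbons are stereocentres, cis-fused across C7–C8 to an α-methyl-γ-butyrolactone (O–C8, C12=O, C11 with methyl C13); C11 is the seventh stereocentre, its methyl on the convex face, cis to H7. C10 is an all-carbon quaternary centre carrying methyl C14 (which defines the β face) and the vinyl group C1=C2 (α). Its neighbour C5 carries the 2-formylvinyl group C4(=C3H2)–C15HO on the β face, so C1=C2–C10–C5–C4=C3 is the elemane 1,5-diene with trans alkenyl groups on a vicinal quaternary/tertiary pair. Going round the ring, C4 on C5, the isobutyrate oxygen on C6, C11 on C7 and the lactone oxygen on C8 are all β and mutually cis; the C9 hydroxyl is α, trans to O8 and cis to the vinyl group. The oxygenated carbons C6 and C9 stand 1,4 to each other across the C5–C10 bond, and each is the carbinol of a homoallylic alcohol (O–C6–C5–C4=C3 and O–C9–C10–C1=C2); this array HO–C9–C10(vinyl)–C5–C6–OH in the cyclohexane is the feature the key step exploits. Fragile groups are the α-substituted acrolein (Michael acceptor, prone to base-induced shift of the alkene into C4=C5 and to over-oxidation), the epimerisable C11, the isobutyrate, and the 1,5-diene and 3-hydroxy-1,5-diene arrays, which rule out potassium alkoxides and very high temperatures. The real difficulty is the contiguous hexad: the vinyl-bearing quaternary C10 wedged between two stereocentres, and the all-cis tetrad C5–C8, in which either three β groups (O6, O8, C14) or two carbon branches (C4, C11) must be 1,3-diaxial, so several centres have to be set kinetically.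

## Logic of the disconnections

**22 ⇒ 20 (through 21).** The O–C8 bond of the lactone and the C9–O bond of the hydroxyl are cut together: a retro anti-hydroxylactonisation of a C8=C9 alkene by the C12 ester. The trans relationship of O8 (β) and O9 (α) and the cis ring fusion are exactly what anti opening of an α-epoxide by a β side-chain carbonyl gives. Two stereocentres and the second ring disappear. The forward step must epoxidise only C8=C9 and only from the α face, which requires C3=C4 to be already conjugated to C15=O.

**20 ⇒ 18.** The C15–O bonds are cut (formyl back to methyl). An isopropenyl group survives the organoboron and thermal steps, whereas the enal would not. The most fragile group is thereby absent from all earlier intermediates. The forward allylic oxidation must prefer the C15 methyl over the one allylic hydrogen of the ring alkene.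

**18 ⇒ 15 + 16.** The C7–C11 bond is cut by a retro-[3,3] shift, which returns the alkene to C7=C8 and an oxygen to C9 on the β face. A β C9–O bond is the natural relay for a β C7–C11 bond, and the same step can set C11. The three-carbon lactone unit and two stereocentres are removed, leaving a 1,4-dioxygenated cyclohexene. The forward step needs a free β C9 hydroxyl, a blocked C6 oxygen, and conditions that spare an isobutyrate.

**15 ⇒ 13 + 14.** The C6–O bond of the ester is cut with inversion. One operation then installs the acyl group, gives C6 its β configuration and tells the two carbinols apart, since C9 is neopentylic. The precursor is a free trans-1,4-diol with every substituent but C14 equatorial, the diastereomer that a chair-controlled double allylation should deliver. The forward step is an SN2 displacement at a secondary allylic carbon that must not touch C9.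

**13 ⇒ 10 + 8.** The C5–C6 and C9–C10 bonds are cut: each is the Cα–Cβ bond of a homoallylic alcohol, and the two retrons share the C5–C10 bond. The ring opens into a C4 dialdehyde and a C8 bis-metallated diene, and the origin of four contiguous stereocentres, the quaternary one included, is reduced to a single boron-bearing carbon. The forward step must add the secondary allylic boronate first and the newly formed primary one second, and needs Z geometry in both partners.

**10 ⇒ 6 + 9.** The C1–B and C2–B bonds are cut. The precursor is an achiral hydrocarbon, and chirality enters by catalysis. The forward step must be a 1,2- and not a 1,4-addition; the Z geometry at C10=C5 is what should secure this.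

**8 ⇒ 7.** The two formyl oxygens are reconnected through one ring oxygen. The Z geometry of the dialdehyde is inherited from a five-membered heteroarene. The forward oxidative ring opening must be neutral and leave no reagent residue.

**6 ⇒ 5 ⇒ 4 ⇒ 3 ⇒ 1 + 2.** C1=C2 is cut (methylenation), the oxidation level at C1 is adjusted twice, and C10=C5 is cut by a Z-selective olefination. The triene is reduced to two commercial compounds. The only demand is that the Z geometry, set in the first step, is not lost at the enal stage.

## Other disconnections considered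

**Alternative 1:** (the first that comes to mind) Cut C5–C10 by a retro-Cope rearrangement to the trans,trans-germacra-1(10),4-dien-12,8-olide A1. The forward key step is the thermal [3,3] shift through the chair of the ten-membered ring, which would set C5 and C10. A1 is not simpler than the target: it is a cyclodecadiene with two trisubstituted trans alkenes, one a conjugated enal, and C6, C7, C8, C9 and C11 still have to be set on a conformationally mobile medium ring. The Cope step settles two of seven centres and leaves the hard part to a macrocyclisation. The chosen plan makes the same 1,5-diene without a medium ring.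

**Alternative 2:** Cut C5–C6 and C9–C10 in the Diels–Alder sense. The forward key step is a [4+2] cycloaddition of (2E)-2-methyl-4-oxopent-2-enal A2 with (1E,3E)-buta-1,3-diene-1,4-diyl diacetate A3 to give adduct A4, in which C1 and C4 are still carbonyl carbons. Absolute configuration would rest on an asymmetric cycloaddition between a sluggish diacyloxydiene and a trisubstituted 4-oxo-enal whose two carbonyl groups compete for the catalyst and for the endo position. A4 would then need double methylenation of carbonyl groups that are β to acyloxy leaving groups (elimination), and several operations to tell the cis C6 and C9 oxygens apart. The chosen plan forms the same two ring bonds but delivers the vinyl and isopropenyl groups directly, sets absolute configuration in a separate catalytic step, and gives the two oxygens different configurations that are addressed selectively.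

**Alternative 3:** Cut C6–C7. The forward key step is a ketyl–olefin radical cyclisation with SmI2 of the formyl butenolide A5, the C6 ketyl attacking C7 of the butenolide in a 6-exo closure; it would set C6, C7 and, by protonation, C11. Cyclisations of this kind place the new hydroxyl anti to the new side chain, that is C6–O trans to C7–C11, the opposite of what the target needs. A5 also already carries C5, C8, C9 and the quaternary C10 on an open chain, each of which needs its own stereocontrolled step. The step therefore attacks the easier half of the problem and the route would be longer.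

Key step: step 7

Assumption: the (S,S)-configured ligand in step 6 is assumed to give the (S)-boronate 10; the sense of induction cannot be fixed from first principles, and the antipodal ligand is used if it proves opposite.

## Route

Step 1
Reactants: 1 2-methylprop-2-enal (methacrolein); 2 ethyl 2-[bis(2,2,2-trifluoroethoxy)phosphoryl]propanoate
Product: 3 ethyl (2Z)-2,4-dimethylpenta-2,4-dienoate
Conditions: KN(SiMe3)2, 18-crown-6, THF, −78 °C
Reagents that add atoms: ethyl 2-[bis(2,2,2-trifluoroethoxy)phosphoryl]propanoate (2), CCOC(=O)C(C)P(=O)(OCC(F)(F)F)OCC(F)(F)F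
Why: Still–Gennari variant of the Horner–Wadsworth–Emmons olefination: with the electron-poor bis(trifluoroethyl) phosphonate and a dissociated potassium counter-ion the kinetic syn-oxaphosphetane collapses before it equilibrates, so the trisubstituted alkene should form with the ester cis to the isopropenyl group (Z); no stereocentre is formed.

Step 2
Reactants: 3 ethyl (2Z)-2,4-dimethylpenta-2,4-dienoate
Product: 4 (2Z)-2,4-dimethylpenta-2,4-dien-1-ol
Conditions: i-Bu2AlH (2.2 equiv), CH2Cl2, −78 °C; aq. KNaC4H4O6 work-up
Reagents that add atoms: none
Why: Standard 1,2-reduction of an enoate by i-Bu2AlH at low temperature; the Z trisubstituted alkene is not touched.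

Step 3
Reactants: 4 (2Z)-2,4-dimethylpenta-2,4-dien-1-ol
Product: 5 (2Z)-2,4-dimethylpenta-2,4-dienal
Conditions: MnO2 (excess), pentane/CH2Cl2, 0 → 20 °C, dark; used at once
Reagents that add atoms: none
Why: Heterogeneous oxidation of a primary allylic alcohol by MnO2 under neutral conditions, chosen to avoid acid- or base-promoted Z to E isomerisation of the α-methyl enal.

Step 4
Reactants: 5 (2Z)-2,4-dimethylpenta-2,4-dienal
Product: 6 (3Z)-2,4-dimethylhexa-1,3,5-triene
Conditions: Ph3PCH3Br, NaN(SiMe3)2, THF, −78 → 0 °C; product kept as a cold solution
Reagents that add atoms: methyltriphenylphosphonium bromide, C[P+](c1ccccc1)(c1ccccc1)c1ccccc1.[Br-]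
Why: Wittig methylenation with the unstabilised ylide at low temperature attacks only the aldehyde and leaves the adjacent Z alkene unchanged; the volatile hydrocarbon is not heated because a (Z)-1,3,5-triene can electrocyclise on strong heating.

Step 5
Reactants: 7 furan
Product: 8 (2Z)-but-2-enedial
Conditions: dimethyldioxirane (1.0 equiv), acetone, −20 → 0 °C; acetone exchanged for CH2Cl2 in the cold, solution used directly
Reagents that add atoms: dimethyldioxirane, CC1(C)OO1
Why: Epoxidation of furan by the dioxirane followed by spontaneous ring opening of the 2,3-epoxide gives the ene-dial; the cis geometry of the ring is carried into the Z alkene and acetone is the only by-product.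

Step 6
Reactants: 6 (3Z)-2,4-dimethylhexa-1,3,5-triene; 9 bis(pinacolato)diboron
Product: 10 2,2'-[(2S,3Z)-3,5-dimethylhexa-3,5-diene-1,2-diyl]bis(4,4,5,5-tetramethyl-1,3,2-dioxaborolane)
Conditions: Pt(dba)3 (3 mol %), phenylphosphonite of (4S,5S)-2,2-dimethyl-α,α,α′,α′-tetrakis(3,5-diisopropylphenyl)-1,3-dioxolane-4,5-dimethanol (6 mol %), THF, 60 °C
Reagents that add atoms: bis(pinacolato)diboron (9), CC1(C)OB(OC1(C)C)B1OC(C)(C)C(C)(C)O1
Why: Enantioselective 1,2-diboration of a terminal alkene by zerovalent platinum (oxidative addition of B–B, alkene insertion, reductive elimination); the monosubstituted C1=C2 reacts before the 1,1-disubstituted C3=C4, and 1,4-diboration is disfavoured because the s-cis conformer of C2=C1–C10=C5 would drive C2 into the cis isopropenyl group on C5; the chiral phosphonite selects the alkene face and sets the C1 boronate stereocentre (S).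

Step 7
Reactants: 10 2,2'-[(2S,3Z)-3,5-dimethylhexa-3,5-diene-1,2-diyl]bis(4,4,5,5-tetramethyl-1,3,2-dioxaborolane); 8 (2Z)-but-2-enedial
Product: 13 (1S,4S,5S,6S)-5-ethenyl-5-methyl-6-(prop-1-en-2-yl)cyclohex-2-ene-1,4-diol (elemane locants: 6α-OH, 9β-OH, 5β-isopropenyl, 10β-methyl, 10α-vinyl), via mono-allylation aldehyde 11 (not isolated), via bis(borate) ester 12 (not isolated)
Conditions: 8 (1.5 equiv), toluene/CH2Cl2, 0.05 M, 25 → 45 °C; then aq. NaHCO3
Reagents that add atoms: (2Z)-but-2-enedial (8), O=C/C=C\C=O
Why: The secondary allylic boronate of 10 adds to one formyl group of 8 through a closed six-membered Zimmerman–Traxler chair; the closest known reaction type is the tandem diene-diboration/double carbonyl allylboration of 1,4-dicarbonyl compounds, applied here to an unsaturated dialdehyde. Because the isopropenyl group is cis on the γ-carbon C5 it must be axial, and the α-CH2B(pin) group is then forced equatorial to avoid a syn-pentane clash, so the C5–C6 bond forms syn (oxygen trans to isopropenyl on the future ring), the boronate chirality is transferred to C5, and the new C1=C10 alkene of 11 is E. That alkene makes the remaining primary C–B bond allylic, and the Z C7=C8 alkene holds the second formyl group within reach, so a second, intramolecular allylboration forms C9–C10 and closes the cyclohexene, the only ring formed, by 6-exo-trig attack on the carbonyl. Its transition state is a trans-decalin-like pair of chairs in which the ring-forming chain, the C5 isopropenyl group and the C6 borate are equatorial and only the C10 methyl is axial; this places the new C9 oxygen cis to the methyl, the vinyl group trans to the isopropenyl group, and fixes the quaternary centre C10. C5 is thus controlled by the boronate centre from step 6, C6 by the chair of the first addition, and C10 and C9 by C5 and C6 through the bicyclic chair. The step needs 1,2- and γ-selectivity and ring closure faster than oligomerisation: allylboronates add only at the carbonyl carbon through the cyclic transition state, the second boron is inert until the first addition has occurred, and the second addition is intramolecular. Hydrolysis of the two borate esters of 12 on work-up gives 13.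

Step 8
Reactants: 13 (1S,4S,5S,6S)-5-ethenyl-5-methyl-6-(prop-1-en-2-yl)cyclohex-2-ene-1,4-diol; 14 2-methylpropanoic acid
Product: 15 (1R,4S,5S,6S)-5-ethenyl-4-hydroxy-5-methyl-6-(prop-1-en-2-yl)cyclohex-2-en-1-yl 2-methylpropanoate (6β-isobutyrate, 9β-OH)
Conditions: PPh3, diisopropyl azodicarboxylate, 14 (1.5 equiv), toluene, 0 → 25 °C
Reagents that add atoms: 2-methylpropanoic acid (14), CC(C)C(=O)O
Why: Mitsunobu esterification: the alkoxyphosphonium salt forms at the less hindered allylic C6 hydroxyl (the C9 hydroxyl is neopentylic) and is displaced by isobutyrate with inversion, which turns the 6α-alcohol into the 6β-ester of the target and differentiates the two oxygens in one operation; H5 is cis to the leaving group, so no anti-periplanar hydrogen is available for E2.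

Step 9
Reactants: 15 (1R,4S,5S,6S)-5-ethenyl-4-hydroxy-5-methyl-6-(prop-1-en-2-yl)cyclohex-2-en-1-yl 2-methylpropanoate; 16 1,1,1-triethoxypropane (triethyl orthopropionate)
Product: 18 ethyl (11R)-6β-(2-methylpropanoyloxy)elema-1,3,8-trien-12-oate (H5α, H7α, 10β-methyl), via mixed ketene acetal 17 (not isolated)
Conditions: 16 (8 equiv), EtCO2H (0.1 equiv), xylene, 140 °C, ethanol distilled off
Reagents that add atoms: 1,1,1-triethoxypropane (16), CCC(OCC)(OCC)OCC
Why: Johnson–Claisen rearrangement: acid-catalysed exchange at the free C9 hydroxyl and loss of ethanol give ketene acetal 17, whose suprafacial [3,3] shift turns the β C9–O bond into a β C7–C11 bond and moves the alkene to C8=C9; the β groups on C6 and C10 block a chair, so the boat with the C11 methyl turned outward (E ketene acetal, methyl cis to OEt) should dominate and give (11R); the base-free conditions spare the isobutyrate.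

Step 10
Reactants: 18 ethyl (11R)-6β-(2-methylpropanoyloxy)elema-1,3,8-trien-12-oate
Product: 20 ethyl (11R)-6β-(2-methylpropanoyloxy)-15-oxoelema-1,3,8-trien-12-oate, via allylic alcohol 19 (not isolated)
Conditions: SeO2 (1.5 equiv), 1,4-dioxane, 80 °C
Reagents that add atoms: selenium dioxide, O=[Se]=O
Why: Riley allylic oxidation (ene reaction, [2,3] shift, then oxidation of alcohol 19 by excess SeO2) at the methyl group of the 1,1-disubstituted C4=C3 alkene; the vinyl group has no allylic hydrogen, and the one allylic hydrogen of the hindered ring alkene (H7) is deactivated by the flanking ester-bearing and acyloxy-bearing carbons; no stereocentre is touched.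

Step 11
Reactants: 20 ethyl (11R)-6β-(2-methylpropanoyloxy)-15-oxoelema-1,3,8-trien-12-oate
Product: 22 (11R)-9α-hydroxy-6β-(2-methylpropanoyloxy)-15-oxoelema-1,3-dien-12,8β-olide (target; 5R,6S,7S,8S,9S,10S,11R in elemane numbering), via epoxy ester 21 (not isolated)
Conditions: dimethyldioxirane (1.1 equiv), acetone, −20 → 0 °C; evaporate; TsOH·H2O (0.2 equiv), wet CH2Cl2, 25 °C
Reagents that add atoms: dimethyldioxirane, CC1(C)OO1; water, O
Why: Prilezhaev-type epoxidation by the neutral dioxirane should occur only at the electron-rich cis-disubstituted C8=C9 alkene (C3=C4 is now conjugated to the aldehyde, the vinyl group is monosubstituted and neopentylic) and from the α face, anti to the C7 side chain and the C10 methyl; acid then triggers 5-exo opening of the epoxide at C8 by the ester carbonyl oxygen with inversion (C9 is neopentylic), and the dialkoxycarbenium ion is hydrolysed with loss of ethanol, giving the cis-fused lactone (8β-O) and the 9α-hydroxyl.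

## Compound list

1 | 2-methylprop-2-enal (methacrolein) | CC(=C)C=O | starting material
2 | ethyl 2-[bis(2,2,2-trifluoroethoxy)phosphoryl]propanoate | CCOC(=O)C(C)P(=O)(OCC(F)(F)F)OCC(F)(F)F | starting material
3 | ethyl (2Z)-2,4-dimethylpenta-2,4-dienoate | CCOC(=O)/C(C)=C\C(C)=C | intermediate
4 | (2Z)-2,4-dimethylpenta-2,4-dien-1-ol | OC/C(C)=C\C(C)=C | intermediate
5 | (2Z)-2,4-dimethylpenta-2,4-dienal | O=C/C(C)=C\C(C)=C | intermediate
6 | (3Z)-2,4-dimethylhexa-1,3,5-triene | C=C/C(C)=C\C(C)=C | intermediate
7 | furan | c1ccoc1 | starting material
8 | (2Z)-but-2-enedial | O=C/C=C\C=O | intermediate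
9 | bis(pinacolato)diboron | CC1(C)OB(OC1(C)C)B1OC(C)(C)C(C)(C)O1 | starting material
10 | 2,2'-[(2S,3Z)-3,5-dimethylhexa-3,5-diene-1,2-diyl]bis(4,4,5,5-tetramethyl-1,3,2-dioxaborolane) | CC1(C)OB(C[C@H](B2OC(C)(C)C(C)(C)O2)/C(C)=C\C(C)=C)OC1(C)C | intermediate
11 | (2Z,4S,5S,6E)-6-methyl-5-(prop-1-en-2-yl)-8-(pinacolatoboryl)-4-[(pinacolatoboryl)oxy]octa-2,6-dienal | O=C/C=C\[C@H](OB1OC(C)(C)C(C)(C)O1)[C@@H](C(C)=C)/C(C)=C/CB1OC(C)(C)C(C)(C)O1 | intermediate
12 | bis(4,4,5,5-tetramethyl-1,3,2-dioxaborolan-2-yl) ether of diol 13 | C=C[C@]1(C)[C@@H](OB2OC(C)(C)C(C)(C)O2)C=C[C@H](OB2OC(C)(C)C(C)(C)O2)[C@H]1C(C)=C | intermediate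
13 | (1S,4S,5S,6S)-5-ethenyl-5-methyl-6-(prop-1-en-2-yl)cyclohex-2-ene-1,4-diol | C=C[C@]1(C)[C@@H](O)C=C[C@H](O)[C@H]1C(C)=C | intermediate
14 | 2-methylpropanoic acid (isobutyric acid) | CC(C)C(=O)O | starting material
15 | (1R,4S,5S,6S)-5-ethenyl-4-hydroxy-5-methyl-6-(prop-1-en-2-yl)cyclohex-2-en-1-yl 2-methylpropanoate | C=C[C@]1(C)[C@@H](O)C=C[C@@H](OC(=O)C(C)C)[C@H]1C(C)=C | intermediate
16 | 1,1,1-triethoxypropane (triethyl orthopropionate) | CCC(OCC)(OCC)OCC | starting material
17 | (E)-1-ethoxyprop-1-en-1-yl ether of 15 at O9 (mixed ketene acetal) | C=C[C@]1(C)[C@@H](O/C(OCC)=C/C)C=C[C@@H](OC(=O)C(C)C)[C@H]1C(C)=C | intermediate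
18 | ethyl (11R)-6β-(2-methylpropanoyloxy)elema-1,3,8-trien-12-oate | C=C[C@]1(C)C=C[C@@H]([C@@H](C)C(=O)OCC)[C@@H](OC(=O)C(C)C)[C@H]1C(C)=C | intermediate
19 | ethyl (11R)-15-hydroxy-6β-(2-methylpropanoyloxy)elema-1,3,8-trien-12-oate | C=C[C@]1(C)C=C[C@@H]([C@@H](C)C(=O)OCC)[C@@H](OC(=O)C(C)C)[C@H]1C(=C)CO | intermediate
20 | ethyl (11R)-6β-(2-methylpropanoyloxy)-15-oxoelema-1,3,8-trien-12-oate | C=C[C@]1(C)C=C[C@@H]([C@@H](C)C(=O)OCC)[C@@H](OC(=O)C(C)C)[C@H]1C(=C)C=O | intermediate
21 | ethyl (11R)-8α,9α-epoxy-6β-(2-methylpropanoyloxy)-15-oxoelema-1,3-dien-12-oate | C=C[C@]1(C)[C@@H]2O[C@@H]2[C@@H]([C@@H](C)C(=O)OCC)[C@@H](OC(=O)C(C)C)[C@H]1C(=C)C=O | intermediate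
22 | (11R)-9α-hydroxy-6β-(2-methylpropanoyloxy)-15-oxoelema-1,3-dien-12,8β-olide (CNP0198892.2) | C=C[C@]1(C)[C@H](O)[C@H]2OC(=O)[C@H](C)[C@H]2[C@@H](OC(=O)C(C)C)[C@H]1C(=C)C=O | target

## Step count and least certain steps

Total step count: 11. Longest linear sequence: 10 steps (steps 1–4 and 6–11); step 5 is a one-step branch that supplies 8.

**Step 7 (key step).** The dialdehyde may be lost by Z to E isomerisation and oligomerisation while the first allylboration, slowed by the axial isopropenyl group in its chair, is still in progress; the second formyl group may also be captured by another boronate before the ring closes. The fallback sets out from 10 and returns at 13; it separates the two additions and replaces the dialdehyde by a stable, differentiated one. Compound 10 is allylated once with (2Z)-4,4-dimethoxybut-2-enal F1 (from controlled acid hydrolysis of commercial 2,5-dimethoxy-2,5-dihydrofuran). This gives (2Z,4S,5S,6E)-1,1-dimethoxy-6-methyl-5-(prop-1-en-2-yl)-8-(pinacolatoboryl)octa-2,6-dien-4-ol F2, which still holds the primary allylic boronate. LiBF4 in wet acetonitrile at high dilution then releases the C9 aldehyde, which closes the ring through the same bicyclic chair, and hydrolysis gives 13.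

**Step 9.** Orthoester exchange at the neopentylic C9 hydroxyl may be slow, so that thermal side reactions of the 1,5-diene arrays or erosion of control at C11 take over. The fallback sets out from 15 and returns at 22. Acylation with propanoic anhydride and 4-(dimethylamino)pyridine gives (1R,4S,5S,6S)-5-ethenyl-5-methyl-4-(propanoyloxy)-6-(prop-1-en-2-yl)cyclohex-2-en-1-yl 2-methylpropanoate F3. Soft enolisation with n-Bu2BOTf and i-Pr2NEt at −78 °C (the α-branched isobutyrate should enolise far more slowly) and warming to 25 °C effect an ester-enolate Claisen rearrangement through the same boat, giving (11R)-6β-(2-methylpropanoyloxy)elema-1,3,8-trien-12-oic acid F4. SeO2 as in step 10 gives (11R)-6β-(2-methylpropanoyloxy)-15-oxoelema-1,3,8-trien-12-oic acid F5. Dimethyldioxirane then gives (11R)-8α,9α-epoxy-6β-(2-methylpropanoyloxy)-15-oxoelema-1,3-dien-12-oic acid F6, which should lactonise without added acid to 22.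

**Step 8.** Backside attack at C6 is hindered by the syn C10 methyl group, so SN2′ attack at C8 or ionisation to the allyl cation (elimination, loss of configuration) may compete. The fallback sets out from 13 and returns at 15. MnO2 oxidises the less hindered allylic C6 hydroxyl to (4S,5S,6S)-5-ethenyl-4-hydroxy-5-methyl-6-(prop-1-en-2-yl)cyclohex-2-en-1-one F7. Corey–Bakshi–Shibata reduction (BH3·SMe2 with the enantiomer of 1-methyl-3,3-diphenyltetrahydro-1H,3H-pyrrolo[1,2-c][1,3,2]oxazaborole that delivers hydride to the α face) gives (1R,4S,5S,6S)-5-ethenyl-5-methyl-6-(prop-1-en-2-yl)cyclohex-2-ene-1,4-diol F8. Its less hindered C6 hydroxyl is acylated selectively (2-methylpropanoyl chloride, 2,4,6-collidine, −40 °C) to give 15.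

**Step 6.** Enantioselectivity may be eroded because the reacting alkene is attached to a fully substituted diene carbon, or boron may add across the diene. The fallback sets out from 5 and returns at 10. Ohira–Bestmann homologation (dimethyl (1-diazo-2-oxopropyl)phosphonate, K2CO3, MeOH) gives (3Z)-3,5-dimethylhexa-3,5-dien-1-yne F9. Double protoboration of the terminal alkyne, catalysed by CuCl (monovalent copper) with a chiral N-heterocyclic carbene and NaOt-Bu (B2(pin)2, MeOH, THF, −15 °C), gives the vicinal bis(boronate) 10, the second copper–boron addition setting C1.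

**Step 10.** The ene oxidation may also occur at the ring alkene (H7), or the aldehyde may be over-oxidised. The fallback sets out from 18 and returns at 20. Ene-type chlorination with NaOCl and CeCl3·7H2O (CH2Cl2/water, 0 °C), which is selective for 1,1-disubstituted alkenes, gives ethyl (11R)-15-chloro-6β-(2-methylpropanoyloxy)elema-1,3,8-trien-12-oate F10. Ganem oxidation of the allylic chloride with 4-methylmorpholine N-oxide (catalytic KI, acetonitrile, 60 °C) gives 20.

## Further compounds

F1 | step 7 | (2Z)-4,4-dimethoxybut-2-enal | COC(OC)/C=C\C=O
F2 | step 7 | (2Z,4S,5S,6E)-1,1-dimethoxy-6-methyl-5-(prop-1-en-2-yl)-8-(4,4,5,5-tetramethyl-1,3,2-dioxaborolan-2-yl)octa-2,6-dien-4-ol | COC(OC)/C=C\[C@H](O)[C@@H](C(C)=C)/C(C)=C/CB1OC(C)(C)C(C)(C)O1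
F3 | step 9 | (1R,4S,5S,6S)-5-ethenyl-5-methyl-4-(propanoyloxy)-6-(prop-1-en-2-yl)cyclohex-2-en-1-yl 2-methylpropanoate | C=C[C@]1(C)[C@@H](OC(=O)CC)C=C[C@@H](OC(=O)C(C)C)[C@H]1C(C)=C
F4 | step 9 | (11R)-6β-(2-methylpropanoyloxy)elema-1,3,8-trien-12-oic acid | C=C[C@]1(C)C=C[C@@H]([C@@H](C)C(=O)O)[C@@H](OC(=O)C(C)C)[C@H]1C(C)=C
F5 | step 9 | (11R)-6β-(2-methylpropanoyloxy)-15-oxoelema-1,3,8-trien-12-oic acid | C=C[C@]1(C)C=C[C@@H]([C@@H](C)C(=O)O)[C@@H](OC(=O)C(C)C)[C@H]1C(=C)C=O
F6 | step 9 | (11R)-8α,9α-epoxy-6β-(2-methylpropanoyloxy)-15-oxoelema-1,3-dien-12-oic acid | C=C[C@]1(C)[C@@H]2O[C@@H]2[C@@H]([C@@H](C)C(=O)O)[C@@H](OC(=O)C(C)C)[C@H]1C(=C)C=O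
F7 | step 8 | (4S,5S,6S)-5-ethenyl-4-hydroxy-5-methyl-6-(prop-1-en-2-yl)cyclohex-2-en-1-one | C=C[C@]1(C)[C@@H](O)C=CC(=O)[C@H]1C(C)=C
F8 | step 8 | (1R,4S,5S,6S)-5-ethenyl-5-methyl-6-(prop-1-en-2-yl)cyclohex-2-ene-1,4-diol | C=C[C@]1(C)[C@@H](O)C=C[C@@H](O)[C@H]1C(C)=C
F9 | step 6 | (3Z)-3,5-dimethylhexa-3,5-dien-1-yne | C#C/C(C)=C\C(C)=C
F10 | step 10 | ethyl (11R)-15-chloro-6β-(2-methylpropanoyloxy)elema-1,3,8-trien-12-oate | C=C[C@]1(C)C=C[C@@H]([C@@H](C)C(=O)OCC)[C@@H](OC(=O)C(C)C)[C@H]1C(=C)CCl
A1 | alternative 1 | (11R)-9α-hydroxy-6β-(2-methylpropanoyloxy)-15-oxo-trans,trans-germacra-1(10),4-dien-12,8β-olide | O=C/C1=C\[C@H](OC(=O)C(C)C)[C@@H]2[C@@H](C)C(=O)O[C@@H]2[C@@H](O)/C(C)=C/CC1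
A2 | alternative 2 | (2E)-2-methyl-4-oxopent-2-enal | CC(=O)/C=C(\C)C=O
A3 | alternative 2 | (1E,3E)-buta-1,3-diene-1,4-diyl diacetate | CC(=O)O/C=C/C=C/OC(C)=O
A4 | alternative 2 | Diels–Alder adduct: 5β-acetyl-6β,9β-diacetoxy-10α-formyl-10β-methylcyclohex-7-ene (elemane locants) | O=C[C@]1(C)[C@@H](OC(C)=O)C=C[C@@H](OC(C)=O)[C@H]1C(C)=O
A5 | alternative 3 | formyl butenolide: 9-hydroxy-6-oxo-6,7-seco-elema-1,3,7(11)-trien-12,8-olide with the C5, C8, C9 and C10 configurations of the target | O=C[C@@H](C(C)=C)[C@](C)(C=C)[C@H](O)[C@H]1OC(=O)C(C)=C1
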